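# Total synthesis proposal for CNP0265335.1 (37)

## The problem

- **Structure.** Target 37 is a heliangolide. Its carbocycle C1–C10 (germacrane numbering) carries a (4Z)-trisubstituted alkene and a trans-1,10-epoxide, which is the oxide of a 1(10)E alkene. It also carries a trans-fused α-methylene-γ-lactone on C6–C7 (C11–C13, ring oxygen on C6). Two different esters are present: (R)-2-methylbutanoate on C3 and (2R,3R)-epoxyangelate on C8.
- **The ring.** The ten-membered ring is the hardest element. End-to-end closure fights entropy and transannular strain, and it must be done with one Z and one E trisubstituted alkene already correct.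
- **Ring stereocentres.** These fall into three groups.
  - C6(R)/C7(R)/C8(R) is a contiguous triad in which neighbours can control each other.
  - C3(S) is insulated from the triad by C4=C5 and must be imported.
  - C1(R)/C10(R) depend only on which face of the E alkene the ring conformation exposes.
- **Side chains.** The three side-chain centres cannot be induced by the core. They must arrive in enantiopure acyl donors.
- **Fragile groups.** The α-methylene lactone is a Michael acceptor. The 1,10-epoxide lies across the ring from C4=C5 and is prone to acid-triggered transannular cyclisation. Together with the epoxy ester and the two distinct esters, these forbid strong base, strong acid and nucleophiles late in the route.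
- **The enabling feature.** C1 and C6 face each other across the ring.
  - A C1–C6 bond would divide the ring into the cyclohexene C1–C2–C3–C4=C5–C6 and two alkenyl arms, C10(C14)=C9 on C1 and C7=C8 on C6.
  - In that cyclohexene the Z geometry is automatic, C4 holds its methyl and C3 its oxygen.
  - With oxygen on C6 this is a 3-oxido-1,5-diene (C8=C7–C6(O)–C1–C10=C9) on the p-menthane skeleton of trans-carveol 4. The ring can therefore be made by four-atom expansion of a six-membered ring.

## Retrosynthesis

**37 ⇒ 36 (C1–O and C10–O).** The epoxide is removed first because it is the most acid-labile group. C1=C10 of 36 is also the only electron-rich alkene left: C4=C5 carries two allylic acyloxy groups and C11=C13 is conjugated. The forward step needs one face only, and that face is exposed only once the trans-lactone has fixed the C6–C7 torsion. This is why the epoxide is not introduced earlier.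

**36 ⇒ 33 + 34, and 33 ⇒ 32 (O3–acyl, then O3–Si).** Cutting the C3 ester before the C8 ester lets a single silyl ether carry C3 through the whole route. The acylation of 33 with acid 34 must be mild and must not epimerise the acid.

**32 ⇒ 29 ⇒ 28 (O6–C12 lactone bond, taken back to the alcohol level at C12).** The α-methylene lactone is traced to the 2-methylene-1,4-diol 29, so C11=C13 is carried from the start and no lactone enolate is ever needed. This choice is what allows the esters to be present early. The forward oxidation must pick the primary allylic alcohol. Only O6 is free to close the ring, because O8 is acylated and O3 is silylated.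

**28 ⇒ 22 + 26 (O8–acyl bond and C6–H bond together).** A separate reduction and esterification would require O6 and O8 to be distinguished. Cutting both bonds at once corresponds to an Evans–Tishchenko reaction of β-hydroxy ketone 22 with epoxy aldehyde 26. That reaction sets C6 anti to C8, installs the epoxyangelate and leaves only O6 free.

**22 ⇒ 20 (C8–O to C8–Si).** Oxygen on C8 cannot pass through the key step, because a β-alkoxy enolate would eliminate. A benzyldimethylsilyl group stands in for it and is exchanged with retention.

**20 ⇒ 17 (reconnect C1–C6, cut C8–C9: the key disconnection).**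
- Among the transannular pairs only C1/C6 places the oxygen-bearing carbon at the carbinol position of a 1,5-diene and the Z alkene inside a six-membered ring. The C5/C10 pair gives an ordinary Cope system whose equilibrium favours the six-membered ring.
- Precursor 17 has one small ring and three stereocentres, two of which are sacrificial.
- The forward reaction must deliver the ring, the 1(10)E alkene, C8 by chirality transfer and C7 on quenching.
- C11 is placed on C7 beforehand on purpose. The outer face of the ring enolate must receive the proton, not the carbon substituent, to give H-7 α.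

**17 ⇒ 6 + 15 (C6–C7).** A 1,2-addition joins the two halves. The forward step must come anti to the isopropenyl group of 6. The nucleophile from 15 must have silicon trans to the metal, so that silicon is equatorial in the chair.

**6 ⇒ 5 ⇒ 4 ⇒ 2 ⇒ 1.**
- Enone 6 is trans-carveol 4 oxidised at its only ring allylic CH2.
- The required (1S,5R) isomer has OH trans to isopropenyl, which direct reduction of carvone does not give.
- It follows from (S)-carvone 1 by epoxidation and Wharton transposition.

**15 ⇒ 14 ⇒ 10 + 13, and 26 ⇒ 25 ⇒ 24 ⇒ 23.** The stannane comes from syn hydrostannation of enyne 14, made by Sonogashira union of bromide 10 and alkyne 13. The aldehyde comes from methyl angelate 23 by reduction, asymmetric epoxidation and oxidation.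

## Roads not taken

**Alternative 1: cut C6–C7 and O6–C12 (the most obvious plan).**
- Forward key step: intramolecular Nozaki–Hiyama–Kishi or Barbier allylation of the Z-enal in the seco compound A1 by its 2-(bromomethyl)acrylate end, followed by lactonisation.
- A1 needs a long linear build in which both trisubstituted alkenes and the C3 and C8 carbinols are each made by separate stereoselective steps.
- The Z-enal can isomerise to E under Lewis-acidic metal salts.
- The allylmetal carries the C8 oxygen next to its nucleophilic γ-carbon, so reductive 1,4-elimination to a diene competes.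
- The C6/C7 outcome rests on a high-dilution macrocyclic transition state with no firm model for the 4Z series.
- The chosen plan makes the ring from a six-membered ring without dilution and takes Z from the ring itself.

**Alternative 2: cut C1=C10.**
- Forward key step: ring-closing metathesis of lactone diene A2 with the second-generation Grubbs catalyst.
- A trisubstituted alkene would have to form in a ten-membered ring with E geometry, where strain tends to favour Z or oligomers.
- The α-methylene lactone is a competing alkene.
- All four ring stereocentres and the Z alkene must exist beforehand, so the key step solves only the closure.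

**Alternative 3: cut C6–C7 as a [2,3]-Wittig ring contraction of the 13-membered bis-allylic ether A3.**
- The shift would create C6–C7, the C6 hydroxyl and C11=C13 together, which is attractive.
- However, A3 is itself a macrocycle with three defined trisubstituted alkenes and needs a macro-etherification.
- Deprotonation can occur at C6 or at C13. A [1,2]-shift competes. The sense at C6/C7 relative to C8 again depends on a macrocyclic transition state.
- The precursor is therefore not simpler than the product, whereas 17 is.

Key step: step 10

Assumption: germacrane numbering (C1–C10 ring, C11–C13 lactone arm, C14 on C10, C15 on C4; α/β as in the usual drawing with H-7 α) is used for all compounds from 17 on, and 1, 7, 8, 11, 12, 23 and 34 are taken as commercial.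

## Steps

Step 1
Reactants: 1 (S)-(+)-carvone
Product: 2 (S)-carvone enone epoxide (oxirane oxygen trans to the isopropenyl group)
Conditions: 30% H2O2, NaOH (cat.), MeOH, 0 °C
Reagents that add atoms: hydrogen peroxide, OO
Why: Weitz–Scheffer nucleophilic epoxidation touches only the enone alkene; hydroperoxide adds axially at the β-carbon anti to the isopropenyl group, so the oxirane should end trans to it.

Step 2
Reactants: 2 (S)-carvone enone epoxide
Product: 4 (1S,5R)-trans-carveol, via epoxy hydrazone 3 (not isolated)
Conditions: N2H4·H2O, AcOH (cat.), MeOH, 0 °C to rt, under N2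
Reagents that add atoms: hydrazine, NN (nitrogen held only in 3)
Why: Wharton transposition: 3 collapses with loss of nitrogen, the C–O bond at the former β-carbon is kept, so the hydroxyl stays trans to the isopropenyl group. The 1,3-shift of functionality turns the (S) centre of 1 into the (5R) centre of 4.

Step 3
Reactants: 4 (1S,5R)-trans-carveol
Product: 5 (1S,5R)-trans-carveol triisopropylsilyl ether
Conditions: TIPSOTf, 2,6-lutidine, CH2Cl2, 0 °C
Reagents that add atoms: triisopropylsilyl triflate, CC(C)[Si](OS(=O)(=O)C(F)(F)F)(C(C)C)C(C)C
Why: Standard silylation of a hindered secondary alcohol. TIPS is chosen because it must survive CrO3, an organolithium, KH and the short fluoride treatment of step 11.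

Step 4
Reactants: 5 trans-carveol triisopropylsilyl ether
Product: 6 (4S,6R)-3-methyl-6-(prop-1-en-2-yl)-4-(triisopropylsilyloxy)cyclohex-2-en-1-one
Conditions: CrO3, 3,5-dimethylpyrazole, CH2Cl2, −20 °C
Reagents that add atoms: chromium trioxide, O=[Cr](=O)=O
Why: Allylic C–H oxidation to an enone with the CrO3–3,5-dimethylpyrazole complex, the reaction type used for ring CH2 groups next to trisubstituted alkenes. The only ring allylic methylene is the future C6, and the bulky silyl ether shields the C3–H. Neither stereocentre is touched, and the low temperature should prevent epimerisation next to the new ketone.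

Step 5
Reactants: 7 4-methoxybenzyl alcohol; 8 2,3-dibromopropene
Product: 10 2-bromoallyl 4-methoxybenzyl ether, via sodium 4-methoxybenzyl oxide 9 (not isolated)
Conditions: NaH, THF, 0 °C to rt
Reagents that add atoms: sodium hydride, [H-].[Na+] (sodium held only in 9)
Why: Williamson ether synthesis at the allylic bromide; the vinylic bromide is inert to substitution.

Step 6
Reactants: 11 benzyl(chloro)dimethylsilane; 12 ethynylmagnesium bromide
Product: 13 benzyl(ethynyl)dimethylsilane
Conditions: THF, 0 °C to rt
Reagents that add atoms: none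
Why: Substitution at silicon by an alkynyl Grignard reagent, the usual access to ethynylsilanes.

Step 7
Reactants: 10 2-bromoallyl 4-methoxybenzyl ether; 13 benzyl(ethynyl)dimethylsilane
Product: 14 benzyl{3-[(4-methoxybenzyloxy)methyl]but-3-en-1-yn-1-yl}dimethylsilane
Conditions: Pd(PPh3)4 (cat.), CuI (cat.), i-Pr2NH, THF, 45 °C
Reagents that add atoms: none
Why: Sonogashira coupling of a 2-bromoalkene with a silyl-capped terminal alkyne. The C–Si bond is stable to amine and CuI, as for other ethynylsilanes.

Step 8
Reactants: 14 silyl enyne
Product: 15 (1E)-1-[benzyl(dimethyl)silyl]-3-[(4-methoxybenzyloxy)methyl]-2-(tributylstannyl)buta-1,3-diene (Sn trans to Si)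
Conditions: Bu3SnH, PdCl2(PPh3)2 (cat.), THF, 0 °C to rt
Reagents that add atoms: tributylstannane, CCCC[SnH](CCCC)CCCC
Why: Palladium-catalysed syn hydrostannation. Tin should go to the alkyne carbon that bears the alkenyl group and is remote from the bulky silyl group, so the electronic and steric bias agree. H and Sn add cis, which places Sn trans to Si.

Step 9
Reactants: 15 dienylstannane; 6 enone
Product: 17 (1R,4S,6R)-1-{(1E)-1-[benzyl(dimethyl)silyl]-3-[(4-methoxybenzyloxy)methyl]buta-1,3-dien-2-yl}-3-methyl-6-(prop-1-en-2-yl)-4-(triisopropylsilyloxy)cyclohex-2-en-1-ol, via dienyllithium 16 (not isolated)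
Conditions: n-BuLi, THF, −78 °C; then 6, −78 °C; H2O
Reagents that add atoms: n-butyllithium, CCCC[Li] (lithium held only in 16)
Why: Tin–lithium exchange with retention, then 1,2-addition of the alkenyllithium to the enone. Equatorial entry anti to the adjacent isopropenyl group should give the trans-1,2-dialkenyl carbinol (new centre C6, OH cis to isopropenyl). The low temperature favours addition over enolisation.

Step 10
Reactants: 17 trans-1,2-dialkenylcyclohexenol
Product: 20 (1(10)E,4Z)-8β-[benzyl(dimethyl)silyl]-12-(4-methoxybenzyloxy)-3β-(triisopropylsilyloxy)germacra-1(10),4,11(13)-trien-6-one (H-7 α), via potassium alkoxide 18 (not isolated), via potassium dienolate 19 (not isolated)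
Conditions: KH, 18-crown-6, THF, 0 to 40 °C; then AcOH in THF, −78 °C
Reagents that add atoms: potassium hydride, [H-].[K+] (potassium held only in 18 and 19)
Why: Deprotonation gives alkoxide 18, whose charge weakens C1–C6 and triggers an anionic oxy-Cope [3,3]-shift in which C1–C6 breaks while C8–C9 forms, so the cyclohexene is enlarged by four atoms to the ten-membered ring (closure by sigmatropic ring expansion, not end-to-end cyclisation), and formation of dienolate 19 makes the step irreversible. The closest known reaction type is the KH/18-crown-6 oxy-Cope ring expansion of trans-1,2-dialkenylcyclohexanols, including adducts of 6-isopropenylcyclohex-2-enones with 1-substituted vinyl metals, to (E)-cyclodec-5-enones. With both alkenyl arms equatorial the unstrained array is the chair, in which C2 and C5 are equatorial; this should give the 1(10)E alkene and the enolate with C5 trans to C8, while C4=C5 is a spectator and keeps its Z geometry. C8 is set by chirality transfer from C1 and C6 (both destroyed): the E vinylsilane places silicon equatorial, so C9 bonds to the face of C8 that leaves Si β and H α. C7 is set on quenching: the enolate plane stands perpendicular to the ring, its inner face is covered by C1=C10, and the proton should enter from outside at the α-carbon of the dienolate, leaving H-7 α and C11 β. The selectivities needed are [3,3] over a [1,3]-shift or the alternative 1,5-diene through C4=C5 (which would need a boat across the ring with an axial isopropenyl group), chair over boat (secured by the trans-diequatorial arms) and α- over γ-protonation (secured by the cold acetic acid quench). Silicon instead of oxygen on C8 is essential, since a β-alkoxy enolate would eliminate.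

Step 11
Reactants: 20 8β-silyl ketone
Product: 22 (1(10)E,4Z)-8β-hydroxy-12-(4-methoxybenzyloxy)-3β-(triisopropylsilyloxy)germacra-1(10),4,11(13)-trien-6-one, via silanol 21 (not isolated)
Conditions: TBAF, THF, 0 °C, short; then KHCO3, 30% H2O2, MeOH/THF, rt
Reagents that add atoms: water, O (oxygen of silanol 21); hydrogen peroxide, OO (oxygen on C8 of 22)
Why: Tamao–Fleming oxidation of a benzyldimethylsilyl group: fluoride cleaves the benzyl–silicon bond, and peroxide then moves C8 from silicon to oxygen with retention, so Si β becomes OH β. The brief cold fluoride exposure should leave the hindered TIPS ether, and isolated alkenes are inert to buffered H2O2.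

Step 12
Reactants: 23 methyl angelate
Product: 24 (Z)-2-methylbut-2-en-1-ol
Conditions: DIBAL-H, CH2Cl2, −78 °C; aqueous work-up
Reagents that add atoms: none
Why: Hydride reduction of the enoate to the allylic alcohol at low temperature, which should not disturb the Z geometry.

Step 13
Reactants: 24 (Z)-2-methylbut-2-en-1-ol
Product: 25 (2S,3R)-2,3-epoxy-2-methylbutan-1-ol
Conditions: Ti(OiPr)4 (cat.), L-(+)-diisopropyl tartrate (cat.), t-BuOOH, 4 Å MS, CH2Cl2, −20 °C
Reagents that add atoms: tert-butyl hydroperoxide, CC(C)(C)OO
Why: Sharpless asymmetric epoxidation. The L-(+)-tartrate catalyst delivers oxygen to the alkene face that gives 2S at the carbinol-bearing carbon, and syn addition to the Z alkene fixes 3R.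

Step 14
Reactants: 25 epoxy alcohol
Product: 26 (2R,3R)-2,3-epoxy-2-methylbutanal
Conditions: TEMPO (cat.), PhI(OAc)2, CH2Cl2, 0 °C to rt
Reagents that add atoms: none
Why: Oxoammonium oxidation of a primary alcohol stops at the aldehyde. The α-carbon is quaternary, so no epimerisation or enolisation is possible.

Step 15
Reactants: 22 β-hydroxy ketone; 26 epoxy aldehyde
Product: 28 (1(10)E,4Z)-8β-[(2R,3R)-2,3-epoxy-2-methylbutanoyloxy]-6α-hydroxy-12-(4-methoxybenzyloxy)-3β-(triisopropylsilyloxy)germacra-1(10),4,11(13)-triene, via hemiacetal 27 (not isolated)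
Conditions: SmI2 (0.3 equiv), 26 (excess), THF, −10 °C
Reagents that add atoms: none
Why: Evans–Tishchenko reduction: hemiacetal 27, bound with the ketone to trivalent samarium, passes its hydride to C6 through a chair six-membered transition state. This gives the 1,3-anti relation (6α-OH to 8β-O) and turns the aldehyde carbon into the C8 ester. The hydride arrives on the outer face of the carbonyl that the ring also prefers, so directed and macrocyclic control are matched.

Step 16
Reactants: 28 hydroxy ester
Product: 29 (1(10)E,4Z)-8β-[(2R,3R)-2,3-epoxy-2-methylbutanoyloxy]-3β-(triisopropylsilyloxy)germacra-1(10),4,11(13)-triene-6α,12-diol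
Conditions: DDQ, CH2Cl2/pH 7 buffer, 0 °C
Reagents that add atoms: none
Why: Oxidative cleavage of the 4-methoxybenzyl ether under neutral conditions. Esters, oxirane, silyl ether and unconjugated alkenes are not attacked.

Step 17
Reactants: 29 6α,12-diol
Product: 32 (1(10)E,4Z)-8β-[(2R,3R)-2,3-epoxy-2-methylbutanoyloxy]-3β-(triisopropylsilyloxy)germacra-1(10),4,11(13)-trien-6α,12-olide, via enal 30 (not isolated), via lactol 31 (not isolated)
Conditions: TEMPO (cat.), PhI(OAc)2 (2.5 equiv), CH2Cl2, rt
Reagents that add atoms: none
Why: Oxidative lactonisation of a 2-methylene-1,4-diol: the primary allylic alcohol is oxidised first, enal 30 is trapped by the 6α-hydroxyl as lactol 31, and this is oxidised on. Only O6 is free, so only the 6,12-olide can form, and its trans fusion follows from C6 and C7.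

Step 18
Reactants: 32 silyl ether lactone
Product: 33 (1(10)E,4Z)-8β-[(2R,3R)-2,3-epoxy-2-methylbutanoyloxy]-3β-hydroxygermacra-1(10),4,11(13)-trien-6α,12-olide
Conditions: HF·pyridine, pyridine, THF, 0 °C to rt
Reagents that add atoms: none
Why: Buffered fluoride desilylation avoids the basic fluoride that would add to the α-methylene lactone. The oxirane next to the ester carbonyl is deactivated toward acid opening.

Step 19
Reactants: 33 3β-alcohol; 34 (R)-2-methylbutanoic acid
Product: 36 (1(10)E,4Z)-8β-[(2R,3R)-2,3-epoxy-2-methylbutanoyloxy]-3β-[(R)-2-methylbutanoyloxy]germacra-1(10),4,11(13)-trien-6α,12-olide, via O-acylisourea 35 (not isolated)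
Conditions: DCC, DMAP (cat.), CH2Cl2, 0 °C
Reagents that add atoms: N,N'-dicyclohexylcarbodiimide, C(=NC1CCCCC1)=NC1CCCCC1 (held only in 35)
Why: Steglich esterification of the only free hydroxyl, with retention at C3. The low temperature and catalytic DMAP should keep the α-centre of the acid intact.

Step 20
Reactants: 36 diester diene
Product: 37 CNP0265335.1, the (1R,10R)-1β,10α-epoxide of 36
Conditions: dimethyldioxirane, acetone/CH2Cl2, −40 to −20 °C
Reagents that add atoms: dimethyldioxirane, CC1(C)OO1
Why: Neutral electrophilic epoxidation. C1=C10 is the only electron-rich alkene, because C4=C5 carries two allylic acyloxy groups and C11=C13 is conjugated. The trans-lactone holds O6 and C11 gauche, which turns the C9–C10=C1–C2 segment so that C14 lies on the β face. Attack on the only open, outer face should then give 1R,10R.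

## Compound list

1 | (S)-(+)-carvone | CC1=CC[C@@H](CC1=O)C(C)=C | starting material
2 | (S)-carvone enone epoxide, oxirane trans to isopropenyl | O=C1C[C@@H](C(C)=C)C[C@@H]2O[C@]12C | intermediate
3 | hydrazone of 2 | NN=C1C[C@@H](C(C)=C)C[C@@H]2O[C@]12C | intermediate
4 | (1S,5R)-trans-carveol | O[C@H]1C[C@H](C(C)=C)CC=C1C | intermediate
5 | (1S,5R)-trans-carveol triisopropylsilyl ether | CC(C)[Si](C(C)C)(C(C)C)O[C@H]1C[C@H](C(C)=C)CC=C1C | intermediate
6 | (4S,6R)-3-methyl-6-(prop-1-en-2-yl)-4-(triisopropylsilyloxy)cyclohex-2-en-1-one | CC(C)[Si](C(C)C)(C(C)C)O[C@H]1C[C@H](C(C)=C)C(=O)C=C1C | intermediate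
7 | 4-methoxybenzyl alcohol | COc1ccc(CO)cc1 | starting material
8 | 2,3-dibromopropene | C=C(Br)CBr | starting material
9 | sodium 4-methoxybenzyl oxide | COc1ccc(C[O-])cc1.[Na+] | intermediate
10 | 2-bromoallyl 4-methoxybenzyl ether | C=C(Br)COCc1ccc(OC)cc1 | intermediate
11 | benzyl(chloro)dimethylsilane | C[Si](C)(Cl)Cc1ccccc1 | starting material
12 | ethynylmagnesium bromide | C#C[Mg]Br | starting material
13 | benzyl(ethynyl)dimethylsilane | C#C[Si](C)(C)Cc1ccccc1 | intermediate
14 | benzyl{3-[(4-methoxybenzyloxy)methyl]but-3-en-1-yn-1-yl}dimethylsilane | C=C(COCc1ccc(OC)cc1)C#C[Si](C)(C)Cc1ccccc1 | intermediate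
15 | (1E)-1-[benzyl(dimethyl)silyl]-3-[(4-methoxybenzyloxy)methyl]-2-(tributylstannyl)buta-1,3-diene | CCCC[Sn](CCCC)(CCCC)/C(=C/[Si](C)(C)Cc1ccccc1)C(=C)COCc1ccc(OC)cc1 | intermediate
16 | dienyllithium from 15 (Li trans to Si) | [Li]/C(=C/[Si](C)(C)Cc1ccccc1)C(=C)COCc1ccc(OC)cc1 | intermediate
17 | (1R,4S,6R)-trans-1,2-dialkenylcyclohexenol | CC(C)[Si](C(C)C)(C(C)C)O[C@H]1C[C@H](C(C)=C)[C@@](O)(/C(=C/[Si](C)(C)Cc2ccccc2)C(=C)COCc2ccc(OC)cc2)C=C1C | intermediate
18 | potassium alkoxide of 17 | CC(C)[Si](C(C)C)(C(C)C)O[C@H]1C[C@H](C(C)=C)[C@@]([O-])(/C(=C/[Si](C)(C)Cc2ccccc2)C(=C)COCc2ccc(OC)cc2)C=C1C.[K+] | intermediate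
19 | potassium dienolate of 20 (C5 trans to C8 on C6=C7) | [K+].[O-]/C1=C(/C(=C)COCc2ccc(OC)cc2)[C@H]([Si](C)(C)Cc2ccccc2)C/C(C)=C/C[C@H](O[Si](C(C)C)(C(C)C)C(C)C)/C(C)=C\1 | intermediate
20 | 8β-silyl germacratrien-6-one | O=C1/C=C(/C)[C@@H](O[Si](C(C)C)(C(C)C)C(C)C)C/C=C(\C)C[C@@H]([Si](C)(C)Cc2ccccc2)[C@H]1C(=C)COCc2ccc(OC)cc2 | intermediate
21 | 8β-(hydroxydimethylsilyl) ketone | O=C1/C=C(/C)[C@@H](O[Si](C(C)C)(C(C)C)C(C)C)C/C=C(\C)C[C@@H]([Si](C)(C)O)[C@H]1C(=C)COCc2ccc(OC)cc2 | intermediate
22 | 8β-hydroxy germacratrien-6-one | O=C1/C=C(/C)[C@@H](O[Si](C(C)C)(C(C)C)C(C)C)C/C=C(\C)C[C@@H](O)[C@H]1C(=C)COCc2ccc(OC)cc2 | intermediate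
23 | methyl angelate | C/C=C(/C)C(=O)OC | starting material
24 | (Z)-2-methylbut-2-en-1-ol | C/C=C(/C)CO | intermediate
25 | (2S,3R)-2,3-epoxy-2-methylbutan-1-ol | OC[C@]1(C)O[C@@H]1C | intermediate
26 | (2R,3R)-2,3-epoxy-2-methylbutanal | O=C[C@]1(C)O[C@@H]1C | intermediate
27 | hemiacetal of 22 (O8) and 26 | O=C1/C=C(/C)[C@@H](O[Si](C(C)C)(C(C)C)C(C)C)C/C=C(\C)C[C@@H](OC(O)[C@]2(C)O[C@@H]2C)[C@H]1C(=C)COCc2ccc(OC)cc2 | intermediate
28 | 6α-hydroxy 8β-epoxyangelate | O[C@@H]1/C=C(/C)[C@@H](O[Si](C(C)C)(C(C)C)C(C)C)C/C=C(\C)C[C@@H](OC(=O)[C@]2(C)O[C@@H]2C)[C@H]1C(=C)COCc2ccc(OC)cc2 | intermediate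
29 | 6α,12-diol | O[C@@H]1/C=C(/C)[C@@H](O[Si](C(C)C)(C(C)C)C(C)C)C/C=C(\C)C[C@@H](OC(=O)[C@]2(C)O[C@@H]2C)[C@H]1C(=C)CO | intermediate
30 | 6α-hydroxy 12-enal | O[C@@H]1/C=C(/C)[C@@H](O[Si](C(C)C)(C(C)C)C(C)C)C/C=C(\C)C[C@@H](OC(=O)[C@]2(C)O[C@@H]2C)[C@H]1C(=C)C=O | intermediate
31 | 6α,12-lactol | C=C1C(O)O[C@@H]2/C=C(/C)[C@@H](O[Si](C(C)C)(C(C)C)C(C)C)C/C=C(\C)C[C@@H](OC(=O)[C@]3(C)O[C@@H]3C)[C@@H]12 | intermediate
32 | 3β-silyloxy heliangolide | C=C1C(=O)O[C@@H]2/C=C(/C)[C@@H](O[Si](C(C)C)(C(C)C)C(C)C)C/C=C(\C)C[C@@H](OC(=O)[C@]3(C)O[C@@H]3C)[C@@H]12 | intermediate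
33 | 3β-hydroxy heliangolide | C=C1C(=O)O[C@@H]2/C=C(/C)[C@@H](O)C/C=C(\C)C[C@@H](OC(=O)[C@]3(C)O[C@@H]3C)[C@@H]12 | intermediate
34 | (R)-2-methylbutanoic acid | CC[C@@H](C)C(=O)O | starting material
35 | O-acylisourea of 34 | CC[C@@H](C)C(=O)OC(=NC1CCCCC1)NC1CCCCC1 | intermediate
36 | 1(10)-ene diester | C=C1C(=O)O[C@@H]2/C=C(/C)[C@@H](OC(=O)[C@H](C)CC)C/C=C(\C)C[C@@H](OC(=O)[C@]3(C)O[C@@H]3C)[C@@H]12 | intermediate
37 | CNP0265335.1 | C=C1C(=O)O[C@@H]2/C=C(/C)[C@@H](OC(=O)[C@H](C)CC)C[C@H]3O[C@]3(C)C[C@@H](OC(=O)[C@]3(C)O[C@@H]3C)[C@@H]12 | target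

## Count and least certain steps

Total step count: 20. Longest linear sequence: 13 (steps 1–4, 9–11, 15–20).

**Step 10 (key step).**
- *Risk:* The congested trisubstituted vinylsilane arm may slow the [3,3]-shift. Cleavage of the alkoxide back to ketone and dienyl anion could then take over, or the dienolate could equilibrate with loss of the C7 configuration or migration of C11=C13 into conjugation.
- *Fallback:* The C7–C11 bond is made after the ring expansion. The fallback sets out from 6 and 13.
  - Radical or palladium-catalysed hydrostannation of 13 gives (E)-1-[benzyl(dimethyl)silyl]-2-(tributylstannyl)ethene F1.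
  - Tin–lithium exchange and addition to 6 give the less hindered carbinol F2.
  - The same KH/18-crown-6 treatment gives the C7-unsubstituted ketone F3.
  - Its potassium enolate (KHMDS) is joined to bromide 10 by palladium-catalysed ketone α-alkenylation (Pd2(dba)3, P(t-Bu)3).
  - The acidic product is deprotonated in the flask to dienolate 19, and cold protonation comes back to the route at 20.

**Step 15.**
- *Risk:* Hemiacetal formation between the hindered 8β-hydroxyl and an α-quaternary aldehyde may be unfavourable. Samarium iodide species may open the oxirane of 26. The acyl group may migrate from O8 to O6.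
- *Fallback:* Acylation and reduction are separated. The fallback sets out from 26 and 22.
  - Pinnick oxidation of 26 gives (2R,3R)-2,3-epoxy-2-methylbutanoic acid F4.
  - Yamaguchi esterification of 22 with F4 gives keto ester F5.
  - Luche reduction at −78 °C relies on attack at the outer face of the ring ketone and comes back at 28.

**Step 11.**
- *Risk:* Basic fluoride may remove the proton on C7, which is both α to the ketone and allylic. This would cause epimerisation or migration of the double bond. Retro-aldol cleavage of the product is also possible.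
- *Fallback:* The carbonyl is taken out during the basic step. The fallback sets out from 20.
  - Luche reduction gives the 6α-allylic alcohol F6.
  - The same fluoride/peroxide sequence gives the 6,8-diol F7.
  - MnO2 oxidises only the allylic C6 hydroxyl and comes back at 22.

**Step 8.**
- *Risk:* Poor regioselectivity of tin delivery, because the branched alkenyl and silyl groups are of similar size, or protodestannylation of the dienylstannane.
- *Fallback:* The geometry is built on the carbinol itself. The fallback sets out from 6, 12, 11 and 10.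
  - Addition of 12 to 6 gives ethynyl carbinol F8.
  - Benzyl(dimethyl)(tributylstannyl)silane F9 is made from 11 and Bu3SnLi. It adds syn under Pd(PPh3)4 with silicon on the terminal and tin on the internal carbon, giving F10.
  - Stille coupling of F10 with 10 (Pd2(dba)3, AsPh3, CuI) comes back at 17.

**Step 4.**
- *Risk:* Competing hydrogen abstraction at C3–H with loss of the silyl ether, or at the isopropenyl group, and epimerisation next to the new ketone.
- *Fallback:* C–H oxidation is replaced by an alkene transposition. The fallback sets out from 5.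
  - mCPBA epoxidises the more substituted ring alkene to give F11.
  - PhSeNa opens it at the secondary carbon to give hydroxy selenide F12.
  - H2O2 effects selenoxide elimination to the tertiary allylic alcohol F13.
  - Babler–Dauben oxidative transposition with PCC comes back at 6.

**Step 20.**
- *Risk:* Poor facial selectivity if a ring conformer with C14 on the α face reacts, or partial attack at C4=C5.
- *Fallback:* Substrate control is replaced by reagent control. The fallback sets out from 36. Shi epoxidation with the D-fructose-derived ketone and Oxone has an inherent sense for E-trisubstituted alkenes that corresponds to 1R,10R. It selects the matching conformer of the interconverting ring and comes back at 37. No new compound is made.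

## Further compounds

F1 | step 10 | (E)-1-[benzyl(dimethyl)silyl]-2-(tributylstannyl)ethene | CCCC[Sn](CCCC)(CCCC)/C=C/[Si](C)(C)Cc1ccccc1
F2 | step 10 | (1R,4S,6R)-1-{(E)-2-[benzyl(dimethyl)silyl]ethenyl}-3-methyl-6-(prop-1-en-2-yl)-4-(triisopropylsilyloxy)cyclohex-2-en-1-ol | CC(C)[Si](C(C)C)(C(C)C)O[C@H]1C[C@H](C(C)=C)[C@@](O)(/C=C/[Si](C)(C)Cc2ccccc2)C=C1C
F3 | step 10 | (1(10)E,4Z)-8β-[benzyl(dimethyl)silyl]-3β-(triisopropylsilyloxy)cyclodecadien-6-one without C7 substituent | O=C1/C=C(/C)[C@@H](O[Si](C(C)C)(C(C)C)C(C)C)C/C=C(\C)C[C@@H]([Si](C)(C)Cc2ccccc2)C1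
F4 | step 15 | (2R,3R)-2,3-epoxy-2-methylbutanoic acid | OC(=O)[C@]1(C)O[C@@H]1C
F5 | step 15 | 8β-epoxyangeloyloxy germacratrien-6-one | O=C1/C=C(/C)[C@@H](O[Si](C(C)C)(C(C)C)C(C)C)C/C=C(\C)C[C@@H](OC(=O)[C@]2(C)O[C@@H]2C)[C@H]1C(=C)COCc2ccc(OC)cc2
F6 | step 11 | 8β-silyl germacratrien-6α-ol | O[C@@H]1/C=C(/C)[C@@H](O[Si](C(C)C)(C(C)C)C(C)C)C/C=C(\C)C[C@@H]([Si](C)(C)Cc2ccccc2)[C@H]1C(=C)COCc2ccc(OC)cc2
F7 | step 11 | germacratriene-6α,8β-diol | O[C@@H]1/C=C(/C)[C@@H](O[Si](C(C)C)(C(C)C)C(C)C)C/C=C(\C)C[C@@H](O)[C@H]1C(=C)COCc2ccc(OC)cc2
F8 | step 8 | (1R,4S,6R)-1-ethynyl-3-methyl-6-(prop-1-en-2-yl)-4-(triisopropylsilyloxy)cyclohex-2-en-1-ol | CC(C)[Si](C(C)C)(C(C)C)O[C@H]1C[C@H](C(C)=C)[C@@](O)(C#C)C=C1C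
F9 | step 8 | benzyl(dimethyl)(tributylstannyl)silane | CCCC[Sn](CCCC)(CCCC)[Si](C)(C)Cc1ccccc1
F10 | step 8 | carbinol with 2-silyl-1-stannylethenyl arm (Si cis to Sn, trans to the ring) | CC(C)[Si](C(C)C)(C(C)C)O[C@H]1C[C@H](C(C)=C)[C@@](O)(/C(=C/[Si](C)(C)Cc2ccccc2)[Sn](CCCC)(CCCC)CCCC)C=C1C
F11 | step 4 | ring epoxide of 5 (oxirane anti to the silyloxy group) | CC(C)[Si](C(C)C)(C(C)C)O[C@H]1C[C@H](C(C)=C)C[C@@H]2O[C@]12C
F12 | step 4 | trans-hydroxy phenylselenide from F11 | CC(C)[Si](C(C)C)(C(C)C)O[C@H]1C[C@H](C(C)=C)C[C@@H]([Se]c2ccccc2)[C@]1(C)O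
F13 | step 4 | tertiary allylic alcohol from F12 | CC(C)[Si](C(C)C)(C(C)C)O[C@H]1C[C@H](C(C)=C)C=C[C@]1(C)O
F0 | step 20 | none | none
A1 | alternative 1 | seco Z-enal 2-(bromomethyl)acrylate, 3,8-bis(TBS) ether | O=C/C=C(/C)[C@@H](O[Si](C)(C)C(C)(C)C)C/C=C(\C)C[C@@H](O[Si](C)(C)C(C)(C)C)/C=C(\CBr)C(=O)OC
A2 | alternative 2 | lactone diene for ring-closing metathesis at C1=C10 | C=C1C(=O)O[C@H](/C=C(/C)[C@@H](O[Si](C)(C)C(C)(C)C)CC=C)[C@H]1[C@H](O[Si](C)(C)C(C)(C)C)CC(C)=C
A3 | alternative 3 | 13-membered bis-allylic ether for [2,3]-Wittig contraction | O1C/C=C(/C)[C@@H](O[Si](C)(C)C(C)(C)C)C/C=C(\C)C[C@@H](O[Si](C)(C)C(C)(C)C)/C=C(\CO[Si](C)(C)C(C)(C)C)C1
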